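**Strategy.** The plan rests on cutting the hindered biaryl bond between C-1 of the 4-methoxy-7-methylnaphthalene-2,5-diol half and C-4 of the 8-methoxy-3-methylnaphthalene-1,7-diol half. The feature exploited is the free C-2 hydroxyl that sits directly beside C-1 in the oxygenated ring of the first half. In the key step this hydroxyl binds the tetravalent lead of aryllead triacetate 24, and the temporary O–Pb bridge delivers the 2-methylnaphthyl group to the neighbouring ring carbon by ligand coupling. The tetra-ortho-substituted axis forms in one operation, with no protecting group on that hydroxyl. Both halves come from isomeric hydroxy-methoxybenzamides by the same directed ortho-metalation, methallylation and anionic ring annulation.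

Key step: step 14

Remark: the target SMILES carries no axial descriptor, so the configurationally stable axis is made as the racemate and no step controls it.

**Step 1**
Reactants: 1 4-hydroxy-2-methoxybenzoic acid
Product: 2 N,N-diethyl-4-hydroxy-2-methoxybenzamide
Conditions: Et2NH, DIC, HOBt, CH2Cl2/DMF, 0 °C → rt
Reagents that add atoms: diethylamine CCNCC
Why: Carbodiimide amide coupling; the HOBt active ester is intercepted by the secondary amine much faster than by the phenol, so the hydroxyl can stay free.

**Step 2**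
Reactants: 2 N,N-diethyl-4-hydroxy-2-methoxybenzamide
Product: 3 N,N-diethyl-2-methoxy-4-[(triisopropylsilyl)oxy]benzamide
Conditions: TIPSCl, imidazole, DMF, rt
Reagents that add atoms: chlorotriisopropylsilane CC(C)[Si](Cl)(C(C)C)C(C)C
Why: Imidazole-mediated silylation of the phenol gives a base-stable ether whose bulk shields both of its ortho positions from the lithiation that follows.

**Step 3**
Reactants: 3 N,N-diethyl-2-methoxy-4-[(triisopropylsilyl)oxy]benzamide
Product: 6 N,N-diethyl-2-methoxy-6-(2-methylprop-2-en-1-yl)-4-[(triisopropylsilyl)oxy]benzamide, via ortho-lithiated benzamide 4 (not isolated), via arylmagnesium bromide 5 (not isolated)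
Conditions: s-BuLi, TMEDA, THF, −78 °C; MgBr2·OEt2, −78 → 0 °C; CH2=C(CH3)CH2Br, 0 °C → rt
Reagents that add atoms: 3-bromo-2-methylprop-1-ene CC(=C)CBr
Why: Directed ortho-metalation: the tertiary amide directs s-BuLi to C-6, its only free ortho position, and lithium-to-magnesium exchange then allows clean allylation.

**Step 4**
Reactants: 6 N,N-diethyl-2-methoxy-6-(2-methylprop-2-en-1-yl)-4-[(triisopropylsilyl)oxy]benzamide
Product: 8 8-methoxy-3-methyl-6-[(triisopropylsilyl)oxy]naphthalen-1-ol, via benzylic allyllithium 7 (not isolated)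
Conditions: LiN(iPr)2 (2.5 equiv), THF, −78 °C → rt; aq NH4Cl
Reagents that add atoms: none
Why: Anionic aromatic ring annulation of an ortho-allylbenzamide: the amide-assisted benzylic deprotonation gives an allyl anion whose terminal carbon acylates on the amide carbonyl in a six-membered closure, and loss of LiNEt2 with enolisation gives the 3-methyl-1-naphthol.

**Step 5**
Reactants: 8 8-methoxy-3-methyl-6-[(triisopropylsilyl)oxy]naphthalen-1-ol
Product: 9 triisopropyl[(5-isopropoxy-4-methoxy-7-methylnaphthalen-2-yl)oxy]silane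
Conditions: 2-iodopropane, K2CO3, acetone, reflux
Reagents that add atoms: 2-iodopropane CC(C)I
Why: Williamson etherification of the only free (peri) hydroxyl; the hindered silyl ether tolerates anhydrous carbonate.

**Step 6**
Reactants: 9 triisopropyl[(5-isopropoxy-4-methoxy-7-methylnaphthalen-2-yl)oxy]silane
Product: 10 5-isopropoxy-4-methoxy-7-methylnaphthalen-2-ol
Conditions: Bu4NF, THF, 0 °C; aq NH4Cl
Reagents that add atoms: none
Why: Fluoride desilylation frees the C-2 hydroxyl and leaves the alkyl ethers untouched.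

**Step 7**
Reactants: 11 3-hydroxy-2-methoxybenzoic acid
Product: 12 N,N-diethyl-3-hydroxy-2-methoxybenzamide
Conditions: Et2NH, DIC, HOBt, CH2Cl2/DMF, 0 °C → rt
Reagents that add atoms: diethylamine CCNCC
Why: Carbodiimide amide coupling, chemoselective for the amine over the phenol as in step 1.

**Step 8**
Reactants: 12 N,N-diethyl-3-hydroxy-2-methoxybenzamide
Product: 13 N,N-diethyl-3-isopropoxy-2-methoxybenzamide
Conditions: 2-iodopropane, K2CO3, DMF, 60 °C
Reagents that add atoms: 2-iodopropane CC(C)I
Why: Williamson etherification gives an isopropyl ether that is inert to alkyllithiums and is only a weak directing group.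

**Step 9**
Reactants: 13 N,N-diethyl-3-isopropoxy-2-methoxybenzamide
Product: 16 N,N-diethyl-3-isopropoxy-2-methoxy-6-(2-methylprop-2-en-1-yl)benzamide, via ortho-lithiated benzamide 14 (not isolated), via arylmagnesium bromide 15 (not isolated)
Conditions: s-BuLi, TMEDA, THF, −78 °C; MgBr2·OEt2, −78 → 0 °C; CH2=C(CH3)CH2Br, 0 °C → rt
Reagents that add atoms: 3-bromo-2-methylprop-1-ene CC(=C)CBr
Why: Directed ortho-metalation: the amide outranks the alkoxy groups as director and C-6 is its only free ortho position; allylation follows after lithium-to-magnesium exchange.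

**Step 10**
Reactants: 16 N,N-diethyl-3-isopropoxy-2-methoxy-6-(2-methylprop-2-en-1-yl)benzamide
Product: 18 7-isopropoxy-8-methoxy-3-methylnaphthalen-1-ol, via benzylic allyllithium 17 (not isolated)
Conditions: LiN(iPr)2 (2.5 equiv), THF, −78 °C → rt; aq NH4Cl
Reagents that add atoms: none
Why: Anionic aromatic ring annulation as in step 4: the allyl anion acylates on the amide carbonyl and the ring aromatises to the 1-naphthol.

**Step 11**
Reactants: 18 7-isopropoxy-8-methoxy-3-methylnaphthalen-1-ol
Product: 19 1,7-diisopropoxy-8-methoxy-3-methylnaphthalene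
Conditions: 2-iodopropane, K2CO3, DMF, 60 °C
Reagents that add atoms: 2-iodopropane CC(C)I
Why: Williamson etherification of the peri hydroxyl completes a protecting-group set that one Lewis acid removes at the end.

**Step 12**
Reactants: 19 1,7-diisopropoxy-8-methoxy-3-methylnaphthalene
Product: 20 1-bromo-4,6-diisopropoxy-5-methoxy-2-methylnaphthalene
Conditions: NBS, MeCN, −20 → 0 °C, dark
Reagents that add atoms: N-bromosuccinimide O=C1CCC(=O)N1Br
Why: Electrophilic aromatic bromination at the alpha carbon para to the C-1 isopropoxy group and ortho to the methyl group, the most activated site; the methoxy group of the other ring is twisted out of conjugation by its two neighbours.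

**Step 13**
Reactants: 20 1-bromo-4,6-diisopropoxy-5-methoxy-2-methylnaphthalene
Product: 23 (4,6-diisopropoxy-5-methoxy-2-methylnaphthalen-1-yl)boronic acid, via naphthyllithium 21 (not isolated), via lithium aryltrimethoxyborate 22 (not isolated)
Conditions: n-BuLi, THF, −78 °C; B(OMe)3, −78 °C → rt; dilute aq HCl, 0 °C
Reagents that add atoms: trimethyl borate COB(OC)OC; water O
Why: Bromine–lithium exchange, borate capture and mild hydrolysis give the boronic acid; the exchange is faster than any ether-directed lithiation at −78 °C.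

**Step 14**
Reactants: 23 (4,6-diisopropoxy-5-methoxy-2-methylnaphthalen-1-yl)boronic acid; 10 5-isopropoxy-4-methoxy-7-methylnaphthalen-2-ol
Product: 25 1-(4,6-diisopropoxy-5-methoxy-2-methylnaphthalen-1-yl)-5-isopropoxy-4-methoxy-7-methylnaphthalen-2-ol, via aryllead triacetate 24 (not isolated)
Conditions: 23 (1.1 equiv), Pb(OAc)4 (1.05 equiv), Hg(OAc)2 (10 mol %), CHCl3, 40 °C; then 10 (1.0 equiv), pyridine, CHCl3, 60 °C
Reagents that add atoms: none
Why: Pinhey arylation: Hg(OAc)2-catalysed boron-to-lead exchange turns 23 into aryllead triacetate 24, pyridine promotes exchange of one acetate for the naphthoxide of 10, and ligand coupling (reductive elimination from tetravalent to divalent lead) moves the aryl group from lead to C-1 of the naphthol, giving a 1-aryl-naphthalen-2(1H)-one that tautomerises to 25. The closest known reaction type is the ortho-C-arylation of phenols, naphthols and beta-dicarbonyl compounds by aryllead triacetates, which is known to build very crowded aryl–carbon bonds. No ring is closed and no stereocentre is created; the new axis is stereogenic but forms without control, as the racemate. The selectivity needed is C-1 over C-3 and carbon over oxygen: the O–Pb bond confines delivery to the two ortho carbons, attack at C-1 keeps the neighbouring benzenoid ring aromatic in the dienone whereas attack at C-3 would not, and C-1 is also para to the methoxy group. The slight excess of 23 over Pb(OAc)4 should leave no free tetravalent lead to oxidise the electron-rich naphthol.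

**Step 15**
Reactants: 25 1-(4,6-diisopropoxy-5-methoxy-2-methylnaphthalen-1-yl)-5-isopropoxy-4-methoxy-7-methylnaphthalen-2-ol
Product: 26 4,5'-dimethoxy-2',7-dimethyl-[1,1'-binaphthalene]-2,4',5,6'-tetrol
Conditions: BCl3, CH2Cl2, −78 → 0 °C; then MeOH/H2O
Reagents that add atoms: none
Why: Lewis-acid dealkylation: BCl3 ionises the secondary isopropyl–oxygen bonds at low temperature, where the methyl ethers, which would need SN2 attack, should stay intact.

**Compound list**
1 | 4-hydroxy-2-methoxybenzoic acid | COc1cc(O)ccc1C(=O)O | starting material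
2 | N,N-diethyl-4-hydroxy-2-methoxybenzamide | CCN(CC)C(=O)c1ccc(O)cc1OC | intermediate
3 | N,N-diethyl-2-methoxy-4-[(triisopropylsilyl)oxy]benzamide | CCN(CC)C(=O)c1ccc(O[Si](C(C)C)(C(C)C)C(C)C)cc1OC | intermediate
4 | [2-(diethylcarbamoyl)-3-methoxy-5-(triisopropylsilyloxy)phenyl]lithium | [Li]c1cc(O[Si](C(C)C)(C(C)C)C(C)C)cc(OC)c1C(=O)N(CC)CC | intermediate (not isolated)
5 | [2-(diethylcarbamoyl)-3-methoxy-5-(triisopropylsilyloxy)phenyl]magnesium bromide | Br[Mg]c1cc(O[Si](C(C)C)(C(C)C)C(C)C)cc(OC)c1C(=O)N(CC)CC | intermediate (not isolated)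
6 | N,N-diethyl-2-methoxy-6-(2-methylprop-2-en-1-yl)-4-[(triisopropylsilyl)oxy]benzamide | CCN(CC)C(=O)c1c(CC(C)=C)cc(O[Si](C(C)C)(C(C)C)C(C)C)cc1OC | intermediate
7 | benzylic allyllithium of 6 (lithium on the benzylic carbon) | [Li]C(C(C)=C)c1cc(O[Si](C(C)C)(C(C)C)C(C)C)cc(OC)c1C(=O)N(CC)CC | intermediate (not isolated)
8 | 8-methoxy-3-methyl-6-[(triisopropylsilyl)oxy]naphthalen-1-ol | Cc1cc(O)c2c(OC)cc(O[Si](C(C)C)(C(C)C)C(C)C)cc2c1 | intermediate
9 | triisopropyl[(5-isopropoxy-4-methoxy-7-methylnaphthalen-2-yl)oxy]silane | Cc1cc(OC(C)C)c2c(OC)cc(O[Si](C(C)C)(C(C)C)C(C)C)cc2c1 | intermediate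
10 | 5-isopropoxy-4-methoxy-7-methylnaphthalen-2-ol | Cc1cc(OC(C)C)c2c(OC)cc(O)cc2c1 | intermediate
11 | 3-hydroxy-2-methoxybenzoic acid | COc1c(O)cccc1C(=O)O | starting material
12 | N,N-diethyl-3-hydroxy-2-methoxybenzamide | CCN(CC)C(=O)c1cccc(O)c1OC | intermediate
13 | N,N-diethyl-3-isopropoxy-2-methoxybenzamide | CCN(CC)C(=O)c1cccc(OC(C)C)c1OC | intermediate
14 | [2-(diethylcarbamoyl)-4-isopropoxy-3-methoxyphenyl]lithium | [Li]c1ccc(OC(C)C)c(OC)c1C(=O)N(CC)CC | intermediate (not isolated)
15 | [2-(diethylcarbamoyl)-4-isopropoxy-3-methoxyphenyl]magnesium bromide | Br[Mg]c1ccc(OC(C)C)c(OC)c1C(=O)N(CC)CC | intermediate (not isolated)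
16 | N,N-diethyl-3-isopropoxy-2-methoxy-6-(2-methylprop-2-en-1-yl)benzamide | CCN(CC)C(=O)c1c(CC(C)=C)ccc(OC(C)C)c1OC | intermediate
17 | benzylic allyllithium of 16 (lithium on the benzylic carbon) | [Li]C(C(C)=C)c1ccc(OC(C)C)c(OC)c1C(=O)N(CC)CC | intermediate (not isolated)
18 | 7-isopropoxy-8-methoxy-3-methylnaphthalen-1-ol | Cc1cc(O)c2c(OC)c(OC(C)C)ccc2c1 | intermediate
19 | 1,7-diisopropoxy-8-methoxy-3-methylnaphthalene | Cc1cc(OC(C)C)c2c(OC)c(OC(C)C)ccc2c1 | intermediate
20 | 1-bromo-4,6-diisopropoxy-5-methoxy-2-methylnaphthalene | Cc1cc(OC(C)C)c2c(OC)c(OC(C)C)ccc2c1Br | intermediate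
21 | (4,6-diisopropoxy-5-methoxy-2-methylnaphthalen-1-yl)lithium | Cc1cc(OC(C)C)c2c(OC)c(OC(C)C)ccc2c1[Li] | intermediate (not isolated)
22 | lithium (4,6-diisopropoxy-5-methoxy-2-methylnaphthalen-1-yl)trimethoxyborate | [Li+].CO[B-](OC)(OC)c1c(C)cc(OC(C)C)c2c(OC)c(OC(C)C)ccc12 | intermediate (not isolated)
23 | (4,6-diisopropoxy-5-methoxy-2-methylnaphthalen-1-yl)boronic acid | Cc1cc(OC(C)C)c2c(OC)c(OC(C)C)ccc2c1B(O)O | intermediate
24 | (4,6-diisopropoxy-5-methoxy-2-methylnaphthalen-1-yl)lead triacetate | Cc1cc(OC(C)C)c2c(OC)c(OC(C)C)ccc2c1[Pb](OC(C)=O)(OC(C)=O)OC(C)=O | intermediate (not isolated)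
25 | 1-(4,6-diisopropoxy-5-methoxy-2-methylnaphthalen-1-yl)-5-isopropoxy-4-methoxy-7-methylnaphthalen-2-ol | COc1cc(O)c(-c2c(C)cc(OC(C)C)c3c(OC)c(OC(C)C)ccc23)c2cc(C)cc(OC(C)C)c12 | intermediate
26 | 4,5'-dimethoxy-2',7-dimethyl-[1,1'-binaphthalene]-2,4',5,6'-tetrol | COc1cc(O)c(-c2c(C)cc(O)c3c(OC)c(O)ccc23)c2cc(C)cc(O)c12 | target

**Totals**
Total step count: 15. Longest linear sequence: 9 steps (steps 7 to 15).

**Steps most likely to fail**

1. Step 14. The ligand coupling at the doubly flanked carbon may be too slow, so that oxidation of the naphthol by tetravalent lead or protodemetalation of the aryllead takes over. Fallback, a Suzuki–Miyaura coupling: setting out from 10, bromination at C-1 (NBS, MeCN, −20 °C) should give 1-bromo-5-isopropoxy-4-methoxy-7-methylnaphthalen-2-ol F1. Etherification (2-iodopropane, K2CO3, DMF) should give 1-bromo-2,5-diisopropoxy-4-methoxy-7-methylnaphthalene F2. Coupling of F2 with boronic acid 23 (Pd(OAc)2, SPhos, K3PO4, toluene/H2O, 100 °C) should give 2,4',5,6'-tetraisopropoxy-4,5'-dimethoxy-2',7-dimethyl-1,1'-binaphthalene F3. BCl3 under the conditions of step 15 would remove all four isopropyl groups, and the fallback comes back to the route at target 26.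

2. Step 12. Positional control may be lost in the bromination, with substitution in the other ring or ortho to the ether. Fallback, bromination under control of the free hydroxyl: setting out from naphthol 18, NBS (CH2Cl2, −78 °C) should brominate para to the much stronger hydroxyl director and give 4-bromo-7-isopropoxy-8-methoxy-3-methylnaphthalen-1-ol F4. Etherification (2-iodopropane, K2CO3, DMF) then comes back to the route at 20.

3. Step 13. The hindered, electron-rich boronic acid may undergo protodeboronation during hydrolysis or handling. Fallback, the tin route: setting out from 20, bromine–lithium exchange (n-BuLi, THF, −78 °C) and quenching with Bu3SnCl should give tributyl(4,6-diisopropoxy-5-methoxy-2-methylnaphthalen-1-yl)stannane F5. Tin-to-lead exchange (Pb(OAc)4, Hg(OAc)2 cat., CHCl3) comes back to the route at aryllead triacetate 24, which is used directly in step 14.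

**Further compounds**
F1 | step 14 | 1-bromo-5-isopropoxy-4-methoxy-7-methylnaphthalen-2-ol | Cc1cc(OC(C)C)c2c(OC)cc(O)c(Br)c2c1
F2 | step 14 | 1-bromo-2,5-diisopropoxy-4-methoxy-7-methylnaphthalene | Cc1cc(OC(C)C)c2c(OC)cc(OC(C)C)c(Br)c2c1
F3 | step 14 | 2,4',5,6'-tetraisopropoxy-4,5'-dimethoxy-2',7-dimethyl-1,1'-binaphthalene | COc1cc(OC(C)C)c(-c2c(C)cc(OC(C)C)c3c(OC)c(OC(C)C)ccc23)c2cc(C)cc(OC(C)C)c12
F4 | step 12 | 4-bromo-7-isopropoxy-8-methoxy-3-methylnaphthalen-1-ol | Cc1cc(O)c2c(OC)c(OC(C)C)ccc2c1Br
F5 | step 13 | tributyl(4,6-diisopropoxy-5-methoxy-2-methylnaphthalen-1-yl)stannane | CCCC[Sn](CCCC)(CCCC)c1c(C)cc(OC(C)C)c2c(OC)c(OC(C)C)ccc12
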